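## Retrosynthetic overview

1. Rufescenolide B (31) ⇐ C8–O angeloylation and C5–O desilylation of macrocyclic alcohol 27.
2. 27 ⇐ aldehyde / 3-(bromomethyl)butenolide 25 by intramolecular divalent-chromium allylation (C7–C8). This closes the nine-membered oxacycle (ten-membered carbocycle) last and turns the butenolide into the trans α-methylene lactone.
3. Butenolide ⇐ ring-closing metathesis of a 2-(bromomethyl)acrylate on the C6 oxygen. The C6–O stereocentre ⇐ Pd-catalysed asymmetric C–O bond formation on butadiene monoepoxide.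
4. Key disconnection, furanone O–C3 (with C1–C2): one-flask union of alkyne 15 with lactic-acid-derived dioxolanone 6, whose unmasked C10 alkoxide closes onto the new ynone. C4/C5 ⇐ Marshall anti-propargylation.
5. Ring order: dioxolanone (chirality relay) → 3(2H)-furanone → butenolide → medium ring with α-methylene lactone.

Assumption: locants C1–C15 are germacrane locants of the target (C1 ketone, C2=C3 enol ether, C4 CHMe, C5 carbinol, C6 lactone carbinol, C7, C8 angelate carbinol, C9 CH2, C10 quaternary, C11–C13 lactone, target 4R,5S,6S,7R,8S,10R), and the (R,R)-Trost ligand is taken to give the 2S ether 11 (otherwise its antipode is used).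

## Route

Step 1
Reactants: 1 (S)-lactic acid; 2 pivalaldehyde
Product: 3 (2S,5S)-2-tert-butyl-5-methyl-1,3-dioxolan-4-one
Conditions: TsOH (cat.), pentane, reflux, Dean–Stark; recrystallise (pentane, −78 °C)
Reagents that add atoms: none
Why: Acid-catalysed acetalisation (Seebach self-regeneration of stereocentres) gives the favoured, crystalline cis acetal, so the lactic acid centre sets the acetal centre.

Step 2
Reactants: 3 (2S,5S)-2-tert-butyl-5-methyl-1,3-dioxolan-4-one; 4 prenyl bromide
Product: 6 (2S,5R)-2-tert-butyl-5-methyl-5-(3-methylbut-2-en-1-yl)-1,3-dioxolan-4-one, via lithium enolate 5 (not isolated)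
Conditions: LDA, THF, −78 °C; then 4, −78 to −30 °C
Reagents that add atoms: none
Why: Seebach enolate alkylation, in which the tert-butyl group blocks one face so prenyl bromide enters trans to it and sets the quaternary centre (future C10, R) with net retention.

Step 3
Reactants: 7 (R)-but-3-yn-2-ol
Product: 8 (R)-but-3-yn-2-yl methanesulfonate
Conditions: MsCl, Et3N, CH2Cl2, −78 to 0 °C
Reagents that add atoms: methanesulfonyl chloride, CS(=O)(=O)Cl
Why: O-sulfonylation of a secondary alcohol, with no change at the stereocentre.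

Step 4
Reactants: 9 2-vinyloxirane (racemic); 10 4-methoxybenzyl alcohol
Product: 11 (S)-2-[(4-methoxybenzyl)oxy]but-3-en-1-ol
Conditions: Pd2(dba)3·CHCl3 (1 mol%), (R,R)-DACH-phenyl Trost ligand (3 mol%), Et3B (1 mol%), CH2Cl2, rt
Reagents that add atoms: none
Why: Trost dynamic kinetic asymmetric allylic etherification (C–O bond formation), in which both epoxide enantiomers pass through interconverting π-allyl palladium complexes and the boron-bound alkoxide is delivered to the internal carbon, setting C6 (S).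

Step 5
Reactants: 11 (S)-2-[(4-methoxybenzyl)oxy]but-3-en-1-ol
Product: 12 (S)-2-[(4-methoxybenzyl)oxy]but-3-enal
Conditions: Dess–Martin periodinane, NaHCO3, CH2Cl2, 0 °C; crude aldehyde used at once
Reagents that add atoms: none
Why: Buffered Dess–Martin oxidation gives the α-alkoxy aldehyde under conditions too mild to epimerise it or move the alkene into conjugation.

Step 6
Reactants: 12 (S)-2-[(4-methoxybenzyl)oxy]but-3-enal; 8 (R)-but-3-yn-2-yl methanesulfonate
Product: 14 (3S,4S,5S)-5-[(4-methoxybenzyl)oxy]-3-methylhept-6-en-1-yn-4-ol, via allenylzinc 13 (not isolated)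
Conditions: Pd(OAc)2 (5 mol%), PPh3 (5 mol%), Et2Zn (3 equiv), THF, −78 to −20 °C
Reagents that add atoms: none
Why: Marshall propargylation, in which anti SN2′ palladation of the mesylate, transmetallation to zinc and a closed SE2′ addition give the anti homopropargylic alcohol, the allene chirality fixing C4 and C5 while zinc chelation by the α-OPMB group supports the required 5,6-syn face.

Step 7
Reactants: 14 (3S,4S,5S)-5-[(4-methoxybenzyl)oxy]-3-methylhept-6-en-1-yn-4-ol
Product: 15 triethyl{[(3S,4S,5S)-5-[(4-methoxybenzyl)oxy]-3-methylhept-6-en-1-yn-4-yl]oxy}silane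
Conditions: TESCl, imidazole, DMF, 0 °C to rt
Reagents that add atoms: chlorotriethylsilane, CC[Si](Cl)(CC)CC
Why: Silyl ether formation on the only free hydroxyl, TES being stable to n-BuLi, DDQ and chromium but removable by fluoride at the end.

Step 8
Reactants: 15 triethyl{[(3S,4S,5S)-5-[(4-methoxybenzyl)oxy]-3-methylhept-6-en-1-yn-4-yl]oxy}silane; 6 (2S,5R)-2-tert-butyl-5-methyl-5-(3-methylbut-2-en-1-yl)-1,3-dioxolan-4-one
Product: 18 (R)-5-[(2R,3S,4S)-4-[(4-methoxybenzyl)oxy]-3-(triethylsilyloxy)hex-5-en-2-yl]-2-methyl-2-(3-methylbut-2-en-1-yl)furan-3(2H)-one, via lithium acetylide 16 (not isolated), via hydroxy ynone 17 (not isolated)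
Conditions: n-BuLi (1.0 equiv), THF, −78 °C; add 6 (1.1 equiv), −78 to −20 °C; then MeOH, −20 °C to rt
Reagents that add atoms: none
Why: Proposed new method: acetal-relay furanone annulation, in which the acetylide acylates the quaternary dioxolanone at its only carbonyl (no α-hydrogen, so no enolisation), the tetrahedral alkoxide collapses on warming with loss of pivalaldehyde to unmask the tertiary C10 alkoxide (17 as its lithium salt) beside the new ynone, and this alkoxide closes 5-endo-dig onto C3 to forge the ring C–O bond with methanol protonating the allenolate; the closest known reaction type is acetylide acylation by lactones or Weinreb amides followed by base- or amine-mediated cyclisation of isolated α′-hydroxy ynones to 3(2H)-furanones, and C10 is carried through untouched.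

Step 9
Reactants: 18 (R)-5-[(2R,3S,4S)-4-[(4-methoxybenzyl)oxy]-3-(triethylsilyloxy)hex-5-en-2-yl]-2-methyl-2-(3-methylbut-2-en-1-yl)furan-3(2H)-one
Product: 19 (R)-5-[(2R,3S,4S)-4-hydroxy-3-(triethylsilyloxy)hex-5-en-2-yl]-2-methyl-2-(3-methylbut-2-en-1-yl)furan-3(2H)-one
Conditions: DDQ, CH2Cl2/pH 7 buffer (10:1), 0 °C
Reagents that add atoms: none
Why: Oxidative PMB ether cleavage (hydride abstraction, then hydrolysis of the oxocarbenium ion) is selective for the electron-rich benzyl ether and leaves the TES ether, the vinylogous ester and the alkenes intact.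

Step 10
Reactants: 19 (R)-5-[(2R,3S,4S)-4-hydroxy-3-(triethylsilyloxy)hex-5-en-2-yl]-2-methyl-2-(3-methylbut-2-en-1-yl)furan-3(2H)-one; 20 2-(bromomethyl)acrylic acid
Product: 22 (3S,4S,5R)-5-[(R)-5-methyl-5-(3-methylbut-2-en-1-yl)-4-oxo-4,5-dihydrofuran-2-yl]-4-(triethylsilyloxy)hex-1-en-3-yl 2-(bromomethyl)acrylate, via O-acylisourea 21 (not isolated)
Conditions: DCC, DMAP (5 mol%), CH2Cl2, 0 °C
Reagents that add atoms: none
Why: Steglich esterification of the only free hydroxyl (C6) places the acrylate on the oxygen that becomes the lactone oxygen.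

Step 11
Reactants: 22 (3S,4S,5R)-5-[(R)-5-methyl-5-(3-methylbut-2-en-1-yl)-4-oxo-4,5-dihydrofuran-2-yl]-4-(triethylsilyloxy)hex-1-en-3-yl 2-(bromomethyl)acrylate
Product: 23 (R)-5-{(1S,2R)-1-[(S)-4-(bromomethyl)-5-oxo-2,5-dihydrofuran-2-yl]-1-(triethylsilyloxy)propan-2-yl}-2-methyl-2-(3-methylbut-2-en-1-yl)furan-3(2H)-one
Conditions: second-generation Grubbs catalyst (H2IMes)(PCy3)Cl2Ru=CHPh (5 mol%), toluene (5 mM), 60 °C
Reagents that add atoms: none
Why: Ring-closing metathesis between the C7 vinyl group and the acrylate gives the five-membered butenolide, the trisubstituted prenyl alkene and the push–pull furanone alkene being much less reactive toward the ruthenium carbene.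

Step 12
Reactants: 23 (R)-5-{(1S,2R)-1-[(S)-4-(bromomethyl)-5-oxo-2,5-dihydrofuran-2-yl]-1-(triethylsilyloxy)propan-2-yl}-2-methyl-2-(3-methylbut-2-en-1-yl)furan-3(2H)-one
Product: 25 2-[(R)-5-{(1S,2R)-1-[(S)-4-(bromomethyl)-5-oxo-2,5-dihydrofuran-2-yl]-1-(triethylsilyloxy)propan-2-yl}-2-methyl-3-oxo-2,3-dihydrofuran-2-yl]acetaldehyde, via diol 24 (not isolated)
Conditions: OsO4 (2 mol%), NaIO4 (4 equiv), 2,6-lutidine, dioxane/H2O (3:1), rt
Reagents that add atoms: osmium tetroxide, O=[Os](=O)(=O)=O (catalytic oxygen carrier); sodium periodate, [Na+].[O-]I(=O)(=O)=O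
Why: Lemieux–Johnson cleavage, in which OsO4 dihydroxylates the electron-rich trisubstituted prenyl alkene in preference to the two electron-poor ring alkenes and periodate cleaves the diol to the C8 aldehyde.

Step 13
Reactants: 25 2-[(R)-5-{(1S,2R)-1-[(S)-4-(bromomethyl)-5-oxo-2,5-dihydrofuran-2-yl]-1-(triethylsilyloxy)propan-2-yl}-2-methyl-3-oxo-2,3-dihydrofuran-2-yl]acetaldehyde
Product: 27 (4R,5S,6S,7R,8S,10R)-8-hydroxy-1-oxo-5-(triethylsilyloxy)-3,10-epoxygermacra-2,11(13)-dien-12,6-olide, via allylchromium 26 (not isolated)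
Conditions: CrCl2 (8 equiv), THF (2 mM, slow addition), rt; aq NH4Cl work-up
Reagents that add atoms: none
Why: Intramolecular Nozaki–Hiyama allylation, in which the allylchromium adds through its γ-carbon (C7) to the aldehyde in a chair transition state, anti to the C5 side chain on C6 (trans lactone, 7R) and with the ring-locked allyl geometry giving the 7,8-anti carbinol (8S), while the alkene moves to the exocyclic C11=C13 position.

Step 14
Reactants: 27 (4R,5S,6S,7R,8S,10R)-8-hydroxy-1-oxo-5-(triethylsilyloxy)-3,10-epoxygermacra-2,11(13)-dien-12,6-olide; 28 angelic acid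
Product: 30 (4R,5S,6S,7R,8S,10R)-8-angeloyloxy-1-oxo-5-(triethylsilyloxy)-3,10-epoxygermacra-2,11(13)-dien-12,6-olide, via mixed anhydride 29 (not isolated)
Conditions: 28, 2,4,6-trichlorobenzoyl chloride, Et3N, toluene, rt; then 27, 75 °C
Reagents that add atoms: none
Why: Yamaguchi-type mixed-anhydride esterification without DMAP acylates the only free hydroxyl (C8) and is known to preserve the Z geometry of angelates.

Step 15
Reactants: 30 (4R,5S,6S,7R,8S,10R)-8-angeloyloxy-1-oxo-5-(triethylsilyloxy)-3,10-epoxygermacra-2,11(13)-dien-12,6-olide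
Product: 31 rufescenolide B
Conditions: HF·pyridine, THF/pyridine, 0 °C to rt
Reagents that add atoms: none
Why: Buffered fluoride desilylation frees the C5 hydroxyl without touching the two esters or dehydrating the β-hydroxy furanone.

## Compound list

1 | (S)-lactic acid | C[C@H](O)C(=O)O | starting material
2 | pivalaldehyde | CC(C)(C)C=O | starting material
3 | (2S,5S)-2-tert-butyl-5-methyl-1,3-dioxolan-4-one | C[C@@H]1O[C@H](C(C)(C)C)OC1=O | intermediate
4 | prenyl bromide (1-bromo-3-methylbut-2-ene) | CC(C)=CCBr | starting material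
5 | lithium enolate of 3, lithium (2S)-2-tert-butyl-5-methyl-1,3-dioxol-4-olate | CC1=C([O-])O[C@@H](C(C)(C)C)O1.[Li+] | intermediate (not isolated)
6 | (2S,5R)-2-tert-butyl-5-methyl-5-(3-methylbut-2-en-1-yl)-1,3-dioxolan-4-one | C[C@]1(CC=C(C)C)O[C@H](C(C)(C)C)OC1=O | intermediate
7 | (R)-but-3-yn-2-ol | C[C@@H](O)C#C | starting material
8 | (R)-but-3-yn-2-yl methanesulfonate | C[C@@H](OS(C)(=O)=O)C#C | intermediate
9 | 2-vinyloxirane (racemic butadiene monoepoxide) | C=CC1CO1 | starting material
10 | 4-methoxybenzyl alcohol | COc1ccc(CO)cc1 | starting material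
11 | (S)-2-[(4-methoxybenzyl)oxy]but-3-en-1-ol | OC[C@@H](OCc1ccc(OC)cc1)C=C | intermediate
12 | (S)-2-[(4-methoxybenzyl)oxy]but-3-enal | O=C[C@@H](OCc1ccc(OC)cc1)C=C | intermediate
13 | ethyl(buta-1,2-dien-1-yl)zinc, axially chiral allenylzinc from 8 | CC[Zn][CH]=[C@@]=[CH]C | intermediate (not isolated)
14 | (3S,4S,5S)-5-[(4-methoxybenzyl)oxy]-3-methylhept-6-en-1-yn-4-ol | C#C[C@H](C)[C@H](O)[C@@H](OCc1ccc(OC)cc1)C=C | intermediate
15 | triethyl{[(3S,4S,5S)-5-[(4-methoxybenzyl)oxy]-3-methylhept-6-en-1-yn-4-yl]oxy}silane | C#C[C@H](C)[C@H](O[Si](CC)(CC)CC)[C@@H](OCc1ccc(OC)cc1)C=C | intermediate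
16 | lithium acetylide of 15 | [Li]C#C[C@H](C)[C@H](O[Si](CC)(CC)CC)[C@@H](OCc1ccc(OC)cc1)C=C | intermediate (not isolated)
17 | (5R,9S,10S,11S)-5-hydroxy-11-[(4-methoxybenzyl)oxy]-2,5,9-trimethyl-10-(triethylsilyloxy)trideca-2,12-dien-7-yn-6-one (present as its lithium alkoxide) | CC(C)=CC[C@@](C)(O)C(=O)C#C[C@H](C)[C@H](O[Si](CC)(CC)CC)[C@@H](OCc1ccc(OC)cc1)C=C | intermediate (not isolated)
18 | (R)-5-[(2R,3S,4S)-4-[(4-methoxybenzyl)oxy]-3-(triethylsilyloxy)hex-5-en-2-yl]-2-methyl-2-(3-methylbut-2-en-1-yl)furan-3(2H)-one | C=C[C@H](OCc1ccc(OC)cc1)[C@@H](O[Si](CC)(CC)CC)[C@@H](C)C1=CC(=O)[C@@](C)(CC=C(C)C)O1 | intermediate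
19 | (R)-5-[(2R,3S,4S)-4-hydroxy-3-(triethylsilyloxy)hex-5-en-2-yl]-2-methyl-2-(3-methylbut-2-en-1-yl)furan-3(2H)-one | C=C[C@H](O)[C@@H](O[Si](CC)(CC)CC)[C@@H](C)C1=CC(=O)[C@@](C)(CC=C(C)C)O1 | intermediate
20 | 2-(bromomethyl)acrylic acid | C=C(CBr)C(=O)O | starting material
21 | O-acylisourea from 20 and DCC | C=C(CBr)C(=O)OC(=NC1CCCCC1)NC1CCCCC1 | intermediate (not isolated)
22 | (3S,4S,5R)-5-[(R)-5-methyl-5-(3-methylbut-2-en-1-yl)-4-oxo-4,5-dihydrofuran-2-yl]-4-(triethylsilyloxy)hex-1-en-3-yl 2-(bromomethyl)acrylate | C=C[C@H](OC(=O)C(=C)CBr)[C@@H](O[Si](CC)(CC)CC)[C@@H](C)C1=CC(=O)[C@@](C)(CC=C(C)C)O1 | intermediate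
23 | (R)-5-{(1S,2R)-1-[(S)-4-(bromomethyl)-5-oxo-2,5-dihydrofuran-2-yl]-1-(triethylsilyloxy)propan-2-yl}-2-methyl-2-(3-methylbut-2-en-1-yl)furan-3(2H)-one | BrCC1=C[C@H](OC1=O)[C@@H](O[Si](CC)(CC)CC)[C@@H](C)C2=CC(=O)[C@@](C)(CC=C(C)C)O2 | intermediate
24 | diol from 23, prenyl replaced by 2,3-dihydroxy-3-methylbutyl (both carbinol epimers) | BrCC1=C[C@H](OC1=O)[C@@H](O[Si](CC)(CC)CC)[C@@H](C)C2=CC(=O)[C@@](C)(CC(O)C(C)(C)O)O2 | intermediate (not isolated)
25 | 2-[(R)-5-{(1S,2R)-1-[(S)-4-(bromomethyl)-5-oxo-2,5-dihydrofuran-2-yl]-1-(triethylsilyloxy)propan-2-yl}-2-methyl-3-oxo-2,3-dihydrofuran-2-yl]acetaldehyde | BrCC1=C[C@H](OC1=O)[C@@H](O[Si](CC)(CC)CC)[C@@H](C)C2=CC(=O)[C@@](C)(CC=O)O2 | intermediate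
26 | allylchromium dichloride from 25 (trivalent chromium) | Cl[Cr](Cl)CC1=C[C@H](OC1=O)[C@@H](O[Si](CC)(CC)CC)[C@@H](C)C2=CC(=O)[C@@](C)(CC=O)O2 | intermediate (not isolated)
27 | (4R,5S,6S,7R,8S,10R)-8-hydroxy-1-oxo-5-(triethylsilyloxy)-3,10-epoxygermacra-2,11(13)-dien-12,6-olide | C=C1C(=O)O[C@@H]2[C@@H](O[Si](CC)(CC)CC)[C@@H](C)C3=CC(=O)[C@@](C)(C[C@H](O)[C@@H]12)O3 | intermediate
28 | angelic acid, (Z)-2-methylbut-2-enoic acid | C/C=C(/C)C(=O)O | starting material
29 | angelic 2,4,6-trichlorobenzoic anhydride | C/C=C(/C)C(=O)OC(=O)c1c(Cl)cc(Cl)cc1Cl | intermediate (not isolated)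
30 | (4R,5S,6S,7R,8S,10R)-8-angeloyloxy-1-oxo-5-(triethylsilyloxy)-3,10-epoxygermacra-2,11(13)-dien-12,6-olide | C=C1C(=O)O[C@@H]2[C@@H](O[Si](CC)(CC)CC)[C@@H](C)C3=CC(=O)[C@@](C)(C[C@H](OC(=O)/C(C)=C\C)[C@@H]12)O3 | intermediate
31 | rufescenolide B | C=C1C(=O)O[C@@H]2[C@@H](O)[C@@H](C)C3=CC(=O)[C@@](C)(C[C@H](OC(=O)/C(C)=C\C)[C@@H]12)O3 | target

## Step count and risks

Total step count: 15 (steps 1–2 make 6, step 3 makes 8, steps 4–15 form the main line).
Longest linear sequence: 12 steps (steps 4–15, from 2-vinyloxirane).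

Three steps most likely to fail:

**Step 8 (the proposed new annulation).** The risks are release of the ynone while acetylide is still present (double addition), base-induced ynone-to-allenone isomerisation at C4, and incomplete ring closure. The fallback uses known chemistry and sets out from 6 and 15. Dioxolanone 6 is opened with MeNH(OMe)·HCl and i-PrMgCl in THF to the Weinreb amide (R)-2-hydroxy-N-methoxy-N,2,5-trimethylhex-4-enamide F1. Lithium acetylide 16 (2.2 equiv, −78 °C) acylates F1, and hydroxy ynone 17 is isolated after a cold acetic acid quench. Compound 17 is then cyclised with Et2NH in EtOH (amine conjugate addition, 5-exo closure, amine loss) and the sequence comes back to the route at 18.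

**Step 13 (chromium-mediated medium-ring closure).** The risks are oligomers, simple reduction of the bromide, or the wrong C7/C8 diastereomer. The fallback sets out from 23 and replaces the in-situ organochromium by an isolable allylboron reagent. Borylation of 23 (B2pin2, Pd2(dba)3, toluene, 50 °C) gives the pinacol allylboronate analogue of 23 F2. Ozonolysis of the prenyl group (O3, CH2Cl2/MeOH, −78 °C, then Me2S) gives the aldehyde analogue of 25 carrying CH2Bpin F3. Sc(OTf)3-catalysed intramolecular allylboration through a closed chair transition state then gives the borate of 27, and aqueous work-up comes back to the route at 27.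

**Step 6 (Marshall propargylation).** The risks are the lability of aldehyde 12 and a mismatched pairing of the reagent with the α-alkoxy centre. The fallback sets out from alcohol 11 and avoids the aldehyde. An iridium-catalysed transfer-hydrogenative anti-propargylation at the alcohol oxidation level is run with trimethyl(but-3-en-1-yn-1-yl)silane (catalyst from [Ir(cod)Cl]2, a SEGPHOS-type ligand, 4-cyano-3-nitrobenzoic acid and Cs2CO3, THF, 60 °C). It gives (3S,4S,5S)-5-[(4-methoxybenzyl)oxy]-3-methyl-1-(trimethylsilyl)hept-6-en-1-yn-4-ol F4. C-desilylation with K2CO3 in MeOH comes back to the route at 14.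

Further compounds
F1 | step 8 | (R)-2-hydroxy-N-methoxy-N,2,5-trimethylhex-4-enamide | CC(C)=CC[C@@](C)(O)C(=O)N(C)OC
F2 | step 13 | pinacol allylboronate analogue of 23 (CH2Bpin in place of CH2Br) | CC1(C)OB(CC2=C[C@H](OC2=O)[C@@H](O[Si](CC)(CC)CC)[C@@H](C)C3=CC(=O)[C@@](C)(CC=C(C)C)O3)OC1(C)C
F3 | step 13 | aldehyde analogue of 25 carrying CH2Bpin in place of CH2Br | CC1(C)OB(CC2=C[C@H](OC2=O)[C@@H](O[Si](CC)(CC)CC)[C@@H](C)C3=CC(=O)[C@@](C)(CC=O)O3)OC1(C)C
F4 | step 6 | (3S,4S,5S)-5-[(4-methoxybenzyl)oxy]-3-methyl-1-(trimethylsilyl)hept-6-en-1-yn-4-ol | C[Si](C)(C)C#C[C@H](C)[C@H](O)[C@@H](OCc1ccc(OC)cc1)C=C
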